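Rings and locants: the alkene half is ring A (C1–C5, C10; carbinol C3) fused to ring B (C5–C10; C7=C8). The saturated half is ring C (C5'–C10'; C8' bears H and CH3) fused to ring D (carbinol C3'). The bridge is C9–C11–C12–C9', and β is the face of the angular methyl groups.
Last disconnections: C9–C11 by a phosphine-directed syn-SN2' allylic alkylation, which also places C7=C8, and C9'–C12 by a Johnson–Claisen [3,3] shift followed by directed hydrogenation for C8'. Both partners come from one allylic alcohol and so from one enone, C7(=O)–C8(CH3)=C9.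
Key disconnection: C8 (C8') and its methyl group are removed from the C7–C8–C9 unit. Ring C (and ring B) is therefore made from the five-membered ring C5–C6–C7–C9–C10 of a cis-hydrindane, by chloro(methyl)carbene transfer to the C7=C9 silyl enol ether and electrocyclic opening.
Enabling feature: both decalins are cis-fused (H-5 and CH3-10 on one face), and C8 is a single methyl-bearing ring atom between C7 and C9. A bicyclo[4.3.0] enone takes up the C10 methyl group cis to H-5 and releases its enolate as the C7=C9 enol ether, which is exactly the bond into which C8 must be inserted.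
Ring order: ring D (= ring A) and the five-membered ring form together (Pauson–Khand), then five → six (ring C = ring B), then union of the halves.

Key step: step 6

Remark: read literally, the SMILES describes cis-fused decalins (H-5/CH3-10 and H-5'/CH3-10' cis, both hydroxyl groups on the opposite α face). The route is built for exactly this isomer, (3R,5S,9S,10R,3'R,5'S,8'R,9'S,10'R). Compounds 7–11 carry unprimed locants and serve both halves.

Step 1
Reactants: 1 pent-4-yn-1-ol
Product: 2 pent-4-ynal
Conditions: TEMPO (10 mol %), PhI(OAc)2, CH2Cl2, rt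
Reagents that add atoms: none
Why: The oxoammonium-catalysed (TEMPO) alcohol oxidation should stop at the aldehyde and leave the terminal alkyne untouched; no stereocentre is involved.

Step 2
Reactants: 2 pent-4-ynal; 3 3-methylbuta-1,2-diene
Product: 5 (4R)-3,3-dimethyloct-1-en-7-yn-4-ol, via prenylborane 4 (not isolated)
Conditions: 3, (−)-Ipc2BH [from (+)-α-pinene], THF, −25 → 0 °C; then 2, −78 °C; NaOH, H2O2
Reagents that add atoms: none
Why: Hydroboration of the allene at its CH2 terminus gives the prenylborane, and its Brown-type asymmetric allylboration (closed chair transition state with allylic transposition) joins C3 to the tertiary carbon C4, so the gem-dimethyl and vinyl groups arrive together and the isopinocampheyl groups set C3 as R.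

Step 3
Reactants: 5 (4R)-3,3-dimethyloct-1-en-7-yn-4-ol
Product: 6 (4R)-4-(tert-butyldimethylsilyloxy)-3,3-dimethyloct-1-en-7-yne
Conditions: TBSOTf, 2,6-lutidine, CH2Cl2, 0 °C
Reagents that add atoms: tert-butyldimethylsilyl triflate CC(C)(C)[Si](C)(C)OS(=O)(=O)C(F)(F)F
Why: O-silylation with the silyl triflate copes with the neopentyl-type secondary alcohol, and the TBS ether should survive organometallics, hydride and heat until fluoride removes it in step 14.

Step 4
Reactants: 6 (4R)-4-(tert-butyldimethylsilyloxy)-3,3-dimethyloct-1-en-7-yne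
Product: 7 bicyclic enone (3aS,5R)-5-(tert-butyldimethylsilyloxy)-4,4-dimethyl-3,3a,4,5,6,7-hexahydro-2H-inden-2-one (C7=O; C9=C10; H-5 β; 3-OTBS α)
Conditions: Co2(CO)8 (10 mol %), tetramethylthiourea (60 mol %), CO (1 atm), toluene, 70 °C
Reagents that add atoms: carbon monoxide [C-]#[O+]
Why: The intramolecular Pauson–Khand [2+2+1] cycloaddition of the 1,7-enyne, helped by the gem-dimethyl group, closes the carbinol ring and the cyclopentenone C5–C6–C7–C9–C10 at once, and C5 is set by a chair-like tether with OTBS equatorial, which places C6 cis to OTBS (H-5 β).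

Step 5
Reactants: 7 bicyclic enone
Product: 8 cis-hydrindene silyl enol ether (C7(OSiMe3)=C9; CH3-10 β; H-5 β; 3-OTBS α)
Conditions: MeMgBr, CuBr·SMe2 (10 mol %), Me3SiCl, HMPA, THF, −78 → −40 °C; Et3N quench
Reagents that add atoms: methylmagnesium bromide C[Mg]Br; chlorotrimethylsilane C[Si](C)(C)Cl
Why: In this silyl-chloride-accelerated copper-catalysed conjugate addition the methyl group should reach C10 from the face of H-5, because a trans-fused bicyclo[4.3.0] enolate is strained and the axial 4α-methyl group screens the other face, and the enolate is silylated where it forms, giving only the C7=C9 enol ether.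

Step 6
Reactants: 8 cis-hydrindene silyl enol ether
Product: 10 cis-decalin enone (C7=O; C8(CH3)=C9; CH3-10 β; H-5 β; 3-OTBS α), via chlorocyclopropane 9 (not isolated)
Conditions: CH3CHCl2, n-BuLi, Et2O, −40 → −30 °C; then toluene, 110 °C
Reagents that add atoms: 1,1-dichloroethane CC(Cl)Cl
Why: n-BuLi turns CH3CHCl2 into 1,1-dichloroethyllithium, a chloro(methyl)carbenoid that adds to the only C=C bond of 8, the electron-rich C7=C9 enol ether, and closes the three-membered ring C7–C8–C9 of 9 in a concerted [2+1] mode; on heating the C8–Cl bond ionises while the shared C7–C9 bond breaks in a disrotatory two-electron electrocyclic opening, and the 1-silyloxyallyl cation drops Me3SiCl to give 10, so that the five-membered ring C5–C6–C7–C9–C10 becomes the six-membered ring C5–C6–C7–C8–C9–C10. The closest known reaction type is the one-carbon ring expansion of cyclic silyl enol ethers through halocarbene adducts, which turns cyclopentanone enol ethers into 2-methylcyclohex-2-enones. In one operation the step brings in C8 together with its methyl branch, fixes the final ring size and leaves the C7(=O)–C8(CH3)=C9 triad, from which the C7=C8 alkene, C9, C9' and C8' are all derived later by 1,3-transposition; since 10 is used for both halves, it makes ring C and ring B, two of the four rings of the target. No lasting stereocentre is formed: the three centres of 9 (drawn for attack on the convex β face) vanish again, whereas C3, C5 and C10 are spectators, so the cis fusion of the hydrindane is handed on unchanged to the decalin. The selectivity needed is the site of insertion (C7–C9 and not C6–C7), which is fixed by the position of the enol ether double bond as it was formed in step 5. The opening also needs chlorine endo (cis to the five-membered ring), which is secured because the larger methyl group of the carbenoid takes the exo position, away from ring carbons C6 and C10.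

Step 7
Reactants: 10 cis-decalin enone
Product: 11 allylic alcohol (7β-OH, 7S; C8(CH3)=C9)
Conditions: (R)-2-methyl-CBS-oxazaborolidine (20 mol %), BH3·SMe2, THF, −20 °C; aq. NH4Cl
Reagents that add atoms: none
Why: In the Corey–Bakshi–Shibata reduction the (R)-catalyst reads the C8 alkenyl side as large and C6H2 as small and should deliver hydride to the α face of C7 in 1,2-fashion, so the 7β (S) carbinol is set by catalyst control.

Step 8
Reactants: 11 allylic alcohol (first portion, becomes the saturated half)
Product: 13 ethyl ester (C9'β–C12H2–CO2Et; C7'=C8'), via ketene acetal 12 (not isolated)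
Conditions: MeC(OEt)3, EtCO2H (10 mol %), 140 °C, removal of EtOH
Reagents that add atoms: triethyl orthoacetate CCOC(C)(OCC)OCC
Why: The Johnson–Claisen rearrangement is suprafacial on the allyl unit, so the β C7'–O bond is traded for a β C9'–C12 bond next to the quaternary C10' (C9' set by 1,3-chirality transfer) and the alkene moves to C7'=C8'.

Step 9
Reactants: 13 ethyl ester
Product: 14 primary alcohol (C9'β–C12H2–C11H2OH; C7'=C8')
Conditions: LiAlH4, Et2O, 0 °C
Reagents that add atoms: none
Why: Hydride reduction of the ester touches no stereocentre and no alkene, and it provides the hydroxyl group that steers the next step.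

Step 10
Reactants: 14 primary alcohol
Product: 15 saturated alcohol (8'α-CH3; H-8' β)
Conditions: [Ir(cod)(PCy3)(py)]PF6 (5 mol %), H2 (4 atm), CH2Cl2, rt
Reagents that add atoms: none
Why: In this hydroxyl-directed homogeneous hydrogenation the cationic iridium catalyst binds the C11 hydroxyl of the β side chain and should add H2 to the β face of C7'=C8', which is also the convex face of the cis-decalin, so H-8' is β and the methyl group α (8'R).

Step 11
Reactants: 15 saturated alcohol
Product: 16 primary bromide (C9'β–C12H2–C11H2Br)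
Conditions: CBr4, PPh3, CH2Cl2, 0 °C
Reagents that add atoms: tetrabromomethane BrC(Br)(Br)Br
Why: The Appel reaction converts the unhindered primary alcohol into the bromide under neutral conditions that leave the TBS ether and all stereocentres alone.

Step 12
Reactants: 11 allylic alcohol (second portion, becomes the alkene half)
Product: 17 7β-[2-(diphenylphosphanyl)benzoate] of 11
Conditions: 2-(Ph2P)C6H4CO2H, DCC, DMAP (10 mol %), CH2Cl2, rt, argon
Reagents that add atoms: 2-(diphenylphosphanyl)benzoic acid OC(=O)c1ccccc1P(c1ccccc1)c1ccccc1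
Why: Steglich esterification acylates oxygen, so C7 keeps its configuration, and it installs a leaving group that carries a phosphine donor on the β face.

Step 13
Reactants: 16 primary bromide; 17 7β-[2-(diphenylphosphanyl)benzoate]
Product: 19 bis-TBS ether of the target, via Grignard reagent 18 (not isolated)
Conditions: 16, Mg, Et2O, reflux; then 17, CuBr·SMe2 (50 mol %), Et2O, rt
Reagents that add atoms: none
Why: In this phosphine-directed copper-mediated allylic substitution with a Grignard reagent the alkylcopper species is held by the ester phosphine and delivered to C9 on the face of the leaving group (syn-SN2'), so the C9–C11 bond forms β (C9 set by 1,3-chirality transfer from C7) and the alkene lands at C7=C8.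

Step 14
Reactants: 19 bis-TBS ether of the target
Product: 20 target diol CNP0194061.2
Conditions: HF·pyridine, THF, 0 °C → rt
Reagents that add atoms: none
Why: Fluoride-driven cleavage of both silyl ethers breaks only Si–O bonds, so the carbinol centres C3 and C3', the C7=C8 alkene and all other stereocentres remain as set.

Compound list
1 | pent-4-yn-1-ol | C#CCCCO | starting material
2 | pent-4-ynal | C#CCCC=O | intermediate
3 | 3-methylbuta-1,2-diene | CC(C)=C=C | starting material
4 | (3-methylbut-2-en-1-yl)diisopinocampheylborane, Ipc groups from (+)-α-pinene | CC(C)=CCB([C@@H]1C[C@@H]2C[C@H]([C@H]1C)C2(C)C)[C@@H]1C[C@@H]2C[C@H]([C@H]1C)C2(C)C | intermediate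
5 | (4R)-3,3-dimethyloct-1-en-7-yn-4-ol | C=CC(C)(C)[C@H](O)CCC#C | intermediate
6 | (4R)-4-(tert-butyldimethylsilyloxy)-3,3-dimethyloct-1-en-7-yne | C=CC(C)(C)[C@H](O[Si](C)(C)C(C)(C)C)CCC#C | intermediate
7 | (3aS,5R)-5-(tert-butyldimethylsilyloxy)-4,4-dimethyl-3,3a,4,5,6,7-hexahydro-2H-inden-2-one | O=C1C[C@@H]2C(C)(C)[C@H](O[Si](C)(C)C(C)(C)C)CCC2=C1 | intermediate
8 | cis-hydrindene silyl enol ether: C7(OSiMe3)=C9, CH3-10 and H-5 β, 3-OTBS α, 4,4-dimethyl | C[Si](C)(C)OC=1C[C@@H]2C(C)(C)[C@H](O[Si](C)(C)C(C)(C)C)CC[C@]2(C)C=1 | intermediate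
9 | chlorocyclopropane: C8(Cl)(CH3) bridging C7(OSiMe3) and C9 on the β face, chlorine endo, methyl exo | C[Si](C)(C)O[C@]12C[C@@H]3C(C)(C)[C@H](O[Si](C)(C)C(C)(C)C)CC[C@]3(C)[C@H]1[C@@]2(C)Cl | intermediate
10 | cis-decalin enone: 7-(tert-butyldimethylsilyloxy)-3,4a,8,8-tetramethyl-4a,5,6,7,8,8a-hexahydronaphthalen-2(1H)-one, ring-fusion H and CH3 cis, OTBS on the opposite face | O=C1C[C@@H]2C(C)(C)[C@H](O[Si](C)(C)C(C)(C)C)CC[C@]2(C)C=C1C | intermediate
11 | allylic alcohol: 7β-OH (7S), C8(CH3)=C9, otherwise as 10 | O[C@H]1C[C@@H]2C(C)(C)[C@H](O[Si](C)(C)C(C)(C)C)CC[C@]2(C)C=C1C | intermediate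
12 | ketene acetal: 7β-O–C(OEt)=CH2 derivative of 11 | C=C(OCC)O[C@H]1C[C@@H]2C(C)(C)[C@H](O[Si](C)(C)C(C)(C)C)CC[C@]2(C)C=C1C | intermediate
13 | ethyl ester: C9'β–CH2CO2Et, C7'=C8', cis-decalin, 3'-OTBS α | CC1=CC[C@@H]2C(C)(C)[C@H](O[Si](C)(C)C(C)(C)C)CC[C@]2(C)[C@H]1CC(=O)OCC | intermediate
14 | primary alcohol: C9'β–CH2CH2OH, C7'=C8' | CC1=CC[C@@H]2C(C)(C)[C@H](O[Si](C)(C)C(C)(C)C)CC[C@]2(C)[C@H]1CCO | intermediate
15 | saturated alcohol: C9'β–CH2CH2OH, 8'α-CH3 | OCC[C@H]1[C@H](C)CC[C@@H]2C(C)(C)[C@H](O[Si](C)(C)C(C)(C)C)CC[C@@]21C | intermediate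
16 | primary bromide: C9'β–CH2CH2Br, 8'α-CH3 | BrCC[C@H]1[C@H](C)CC[C@@H]2C(C)(C)[C@H](O[Si](C)(C)C(C)(C)C)CC[C@@]21C | intermediate
17 | 7β-[2-(diphenylphosphanyl)benzoate] of 11 | O=C(c1ccccc1P(c1ccccc1)c1ccccc1)O[C@H]1C[C@@H]2C(C)(C)[C@H](O[Si](C)(C)C(C)(C)C)CC[C@]2(C)C=C1C | intermediate
18 | Grignard reagent from 16 | Br[Mg]CC[C@H]1[C@H](C)CC[C@@H]2C(C)(C)[C@H](O[Si](C)(C)C(C)(C)C)CC[C@@]21C | intermediate
19 | 3,3'-bis(tert-butyldimethylsilyl) ether of the target | CC1=CC[C@@H]2C(C)(C)[C@H](O[Si](C)(C)C(C)(C)C)CC[C@]2(C)[C@H]1CC[C@H]1[C@H](C)CC[C@@H]2C(C)(C)[C@H](O[Si](C)(C)C(C)(C)C)CC[C@@]21C | intermediate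
20 | CNP0194061.2, (3R,5S,9S,10R,3'R,5'S,8'R,9'S,10'R)-diol | CC1=CC[C@@H]2C(C)(C)[C@H](O)CC[C@]2(C)[C@H]1CC[C@H]1[C@H](C)CC[C@@H]2C(C)(C)[C@H](O)CC[C@@]21C | target

Total step count: 14. Longest linear sequence: 13 (steps 1–11, 13, 14); step 12 lies on the short branch from 11.

Steps most likely to fail

Step 13. Delivery of the alkylcopper species to C9, next to the quaternary C10, may be too slow. Attack at the ester carbonyl, direct substitution at C7 and homocoupling of the Grignard reagent could then take over.
The fallback replaces allylic substitution by conjugate addition. It sets out from 16 (through 18) and from enone 10, and it returns at 19.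
- Reagent 18 is added to 10 in a 1,4-sense (CuBr·SMe2, Me3SiCl, HMPA, THF, −78 °C), with attack expected on the convex β face. This gives the C7=C8 trimethylsilyl enol ether F1.
- MeLi (THF, 0 °C) releases the regiodefined lithium enolate F2.
- N-(5-chloropyridin-2-yl)bis(trifluoromethanesulfonimide) converts F2 into the C7 enol triflate F3.
- Formate reduction (Pd(OAc)2, PPh3, HCO2H, Et3N, DMF, 60 °C) replaces the triflate by hydrogen and gives 19.

Step 6. Three processes could cut the throughput:
- Carbenoid transfer to the enol ether carbon next to C10 may be sluggish.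
- n-BuLi may desilylate the enol ether.
- Part of the adduct may form with chlorine exo, and that isomer cannot open.

The fallback changes the mode of ring opening from an electrocyclic to a single-electron process. It sets out from 8 and returns at 10.
- Furukawa-type ethylidene transfer (Et2Zn, CH3CHI2, CH2Cl2, 0 °C) gives the chlorine-free methylcyclopropyl silyl ether F4.
- FeCl3 (DMF, 0 °C) oxidises F4, cleaves the shared C7–C9 bond in a Saegusa-type ring expansion and transfers chlorine to C9. This gives the β-chloro ketone F5, whatever the cyclopropane configuration.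
- NaOAc (MeOH, reflux) eliminates HCl to give 10.

Step 8. At 140 °C, loss of the allylic oxygen function to give a ring B diene may outrun the [3,3] shift, because the new bond forms beside the quaternary C10'.
The fallback replaces the sigmatropic step by a directed substitution. It sets out from 17 and returns at 14.
- Vinylmagnesium bromide with CuBr·SMe2 (Et2O, rt) undergoes the same phosphine-directed syn-SN2' reaction and gives the 9'β-vinyl compound F6.
- 9-BBN (THF, rt) hydroborates only the monosubstituted alkene to give the alkylborane F7.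
- NaOH/H2O2 oxidises F7 to 14.

Further compounds
F1 | step 13 | C7=C8 trimethylsilyl enol ether of the coupled 7-ketone (C9–C11 bond β) | CC1=C(O[Si](C)(C)C)C[C@@H]2C(C)(C)[C@H](O[Si](C)(C)C(C)(C)C)CC[C@]2(C)[C@H]1CC[C@H]1[C@H](C)CC[C@@H]2C(C)(C)[C@H](O[Si](C)(C)C(C)(C)C)CC[C@@]21C
F2 | step 13 | C7=C8 lithium enolate | CC1=C(O[Li])C[C@@H]2C(C)(C)[C@H](O[Si](C)(C)C(C)(C)C)CC[C@]2(C)[C@H]1CC[C@H]1[C@H](C)CC[C@@H]2C(C)(C)[C@H](O[Si](C)(C)C(C)(C)C)CC[C@@]21C
F3 | step 13 | C7 enol triflate | CC1=C(OS(=O)(=O)C(F)(F)F)C[C@@H]2C(C)(C)[C@H](O[Si](C)(C)C(C)(C)C)CC[C@]2(C)[C@H]1CC[C@H]1[C@H](C)CC[C@@H]2C(C)(C)[C@H](O[Si](C)(C)C(C)(C)C)CC[C@@]21C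
F4 | step 6 | methylcyclopropyl silyl ether (C8H(CH3) bridging C7 and C9 on the β face, methyl exo) | C[Si](C)(C)O[C@]12C[C@@H]3C(C)(C)[C@H](O[Si](C)(C)C(C)(C)C)CC[C@]3(C)[C@H]1[C@@H]2C
F5 | step 6 | β-chloro ketone (C7=O, 8α-CH3, 9β-Cl) | O=C1C[C@@H]2C(C)(C)[C@H](O[Si](C)(C)C(C)(C)C)CC[C@]2(C)[C@@H](Cl)[C@@H]1C
F6 | step 8 | 9'β-vinyl compound (C7'=C8') | CC1=CC[C@@H]2C(C)(C)[C@H](O[Si](C)(C)C(C)(C)C)CC[C@]2(C)[C@H]1C=C
F7 | step 8 | B-alkyl-9-borabicyclo[3.3.1]nonane from F6 | CC1=CC[C@@H]2C(C)(C)[C@H](O[Si](C)(C)C(C)(C)C)CC[C@]2(C)[C@H]1CCB1C2CCCC1CCC2
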